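**Retrosynthetic overview**

1. Target ⇐ global desilylation ⇐ penta-TBS macrolide ⇐ ring expansion of a C1–C3 cis-β-lactone: the C27 alkoxide opens the oxetan-2-one, turning the 4-membered lactone into the 28-membered one (C1–O27 bond).
2. Seco β-lactone ⇐ Stille coupling at C17–C18 of a C1–C17 iodovinyl β-lactone with a C18–C28 tetraenylstannane.
3. β-Lactone (C2, C3) ⇐ ketene–aldehyde cyclocondensation of propanoyl chloride with the C3 aldehyde. The C3–C17 polyol ⇐ two-directional allylation of pentane-1,5-diol (C5, C9), mono cross-metathesis with ethyl vinyl ketone, oxa-Michael acetal (C11), syn-aldol with (E)-3-iodoacrolein (C14, C15), anti-reduction (C13).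
4. Stannane ⇐ (Z)-crotylboration of acetaldehyde (C26, C27), cross-metathesis with crotonaldehyde, Horner–Wadsworth–Emmons reaction with an enynyl phosphonate, hydrostannation.
5. Ring order: temporary 1,3-dioxane over O9/O11 (removed later) → oxetan-2-one → 28-membered lactone by expansion of the oxetanone.

Assumption: the SMILES is read as 2S,3R,5S,9S,11S,13R,14R,15R,26R,27R with an all-E C16–C25 pentaene (carbons numbered from the lactone carbonyl, C28 = methyl on C27, C2′ = the extra terminal =CH2 beyond C3 in early intermediates); the enantiomer named for each chiral ligand or reagent ((R)-Cl,MeO-BIPHEP, the (−)-Ipc boron reagents, O-trimethylsilylquinidine) is quoted from memory of the published selectivity, and the antipode is meant if the sense is the opposite.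

**Route**

Step 1
Reactants: 1 prop-2-yn-1-ol
Product: 3 (E)-3-iodoprop-2-en-1-ol, via (E)-3-(tributylstannyl)prop-2-en-1-ol 2 (not isolated)
Conditions: Bu3SnH (1.1 equiv), AIBN (cat.), neat, 80 °C; then I2, CH2Cl2, 0 °C
Reagents that add atoms: tributyltin hydride CCCC[SnH](CCCC)CCCC (tin is in 2 only); iodine II
Why: Radical hydrostannation of the terminal alkyne equilibrates to the (E)-β-vinylstannane and iododestannylation replaces tin with retention of geometry (hydrostannation–iodinolysis).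

Step 2
Reactants: 3 (E)-3-iodoprop-2-en-1-ol
Product: 4 (E)-3-iodoprop-2-enal
Conditions: MnO2 (15 equiv), CH2Cl2, 23 °C, dark; used as a dried solution
Reagents that add atoms: none
Why: MnO2 oxidises the allylic alcohol selectively to the enal without isomerising or cleaving the vinyl iodide (allylic oxidation).

Step 3
Reactants: 5 cis-but-2-ene; 6 acetaldehyde
Product: 8 (2R,3R)-3-methylpent-4-en-2-ol, via (Z)-crotyldiisopinocampheylborane 7 (not isolated)
Conditions: n-BuLi, KOtBu, THF, −78 → −45 °C; (−)-Ipc2BOMe, −78 °C; BF3·OEt2; then 6, −78 °C; NaOH, H2O2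
Reagents that add atoms: (−)-B-methoxydiisopinocampheylborane COB([C@@H]1C[C@@H]2C[C@H]([C@H]1C)C2(C)C)[C@@H]1C[C@@H]2C[C@H]([C@H]1C)C2(C)C (boron and Ipc groups are in 7 only)
Why: Brown crotylboration through a closed chair transition state, the Z-crotyl geometry giving the 26,27-syn pair and the (+)-α-pinene-derived Ipc groups directing attack on the Si face of acetaldehyde (C26 and C27 set).

Step 4
Reactants: 8 (2R,3R)-3-methylpent-4-en-2-ol; 9 (E)-but-2-enal
Product: 10 (2E,4R,5R)-5-hydroxy-4-methylhex-2-enal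
Conditions: 9 (5 equiv), second-generation Hoveyda–Grubbs catalyst RuCl2(H2IMes)(=CH-C6H4-2-OiPr) (5 mol%), CH2Cl2, 40 °C
Reagents that add atoms: none
Why: Olefin cross-metathesis of a terminal alkene with excess electron-poor enal is E-selective and tolerates the free hydroxyl, and the stereocentres are not involved.

Step 5
Reactants: 11 (E)-pent-2-en-4-yn-1-ol
Product: 13 diethyl [(2E)-pent-2-en-4-yn-1-yl]phosphonate, via (E)-5-bromopent-3-en-1-yne 12 (not isolated)
Conditions: PBr3 (0.4 equiv), Et2O, 0 °C; then P(OEt)3 (1.5 equiv), 100 °C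
Reagents that add atoms: phosphorus tribromide BrP(Br)Br (bromine is in 12 only); triethyl phosphite CCOP(OCC)OCC
Why: Conversion of the primary allylic alcohol into the bromide followed by Michaelis–Arbuzov reaction gives the enynyl phosphonate with the E alkene retained.

Step 6
Reactants: 10 (2E,4R,5R)-5-hydroxy-4-methylhex-2-enal; 13 diethyl [(2E)-pent-2-en-4-yn-1-yl]phosphonate
Product: 14 (2R,3R,4E,6E,8E)-3-methylundeca-4,6,8-trien-10-yn-2-ol
Conditions: 13 (1.3 equiv), LiHMDS (2.3 equiv), THF, −78 → 0 °C; aq. NH4Cl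
Reagents that add atoms: none
Why: Horner–Wadsworth–Emmons olefination with the allylic-type phosphonate anion forms C22=C23 E-selectively, the extra base holding the hydroxyl as its inert lithium alkoxide at low temperature.

Step 7
Reactants: 14 (2R,3R,4E,6E,8E)-3-methylundeca-4,6,8-trien-10-yn-2-ol
Product: 15 (2R,3R,4E,6E,8E,10E)-3-methyl-11-(tributylstannyl)undeca-4,6,8,10-tetraen-2-ol
Conditions: Bu3SnH (1.2 equiv), PdCl2(PPh3)2 (2 mol%), THF, 0 °C, dark
Reagents that add atoms: tributyltin hydride CCCC[SnH](CCCC)CCCC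
Why: Palladium-catalysed syn-hydrostannation of the terminal alkyne places tin on the terminal carbon and gives the (E)-vinylstannane, completing the all-E tetraenylstannane without touching the internal alkenes.

Step 8
Reactants: 16 pentane-1,5-diol; 17 allyl acetate
Product: 18 (4S,8S)-undeca-1,10-diene-4,8-diol
Conditions: [Ir(cod)Cl]2 (5 mol%), (R)-Cl,MeO-BIPHEP (10 mol%), 4-chloro-3-nitrobenzoic acid (20 mol%), Cs2CO3 (40 mol%), 17 (10 equiv), 1,4-dioxane, 90 °C
Reagents that add atoms: none
Why: Krische-type iridium-catalysed transfer-hydrogenative double allylation, in which each primary alcohol is dehydrogenated in situ and allylated under ligand control (C5 and C9 set) and the second addition amplifies the ee of the C2-symmetric diol.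

Step 9
Reactants: 18 (4S,8S)-undeca-1,10-diene-4,8-diol; 19 pent-1-en-3-one
Product: 20 (4E,7S,11S)-7,11-dihydroxytetradeca-4,13-dien-3-one
Conditions: 19 (1.1 equiv, slow addition), second-generation Hoveyda–Grubbs catalyst RuCl2(H2IMes)(=CH-C6H4-2-OiPr) (3 mol%), CH2Cl2, 40 °C; stopped near half conversion of the alkene ends, recovered 18 recycled
Reagents that add atoms: none
Why: Cross-metathesis with the electron-poor vinyl ketone gives the (E)-enone, and because the two alkenes of 18 are homotopic a single reaction at either end gives the same mono-enone.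

Step 10
Reactants: 20 (4E,7S,11S)-7,11-dihydroxytetradeca-4,13-dien-3-one; 6 acetaldehyde
Product: 21 dioxane ethyl ketone 1-[(4S,6S)-6-[(4S)-4-hydroxyhept-6-en-1-yl]-2-methyl-1,3-dioxan-4-yl]butan-2-one
Conditions: 6 (5 equiv), Bi(NO3)3·5H2O (10 mol%), CH2Cl2, 23 °C
Reagents that add atoms: none
Why: Bismuth nitrate-mediated hemiacetal formation and intramolecular oxa-conjugate addition under thermodynamic control gives the all-equatorial 1,3-dioxane, which fixes C11 syn to C9, while the remote homoallylic alcohol has no acceptor and is unchanged.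

Step 11
Reactants: 21 dioxane ethyl ketone; 4 (E)-3-iodoprop-2-enal
Product: 23 syn-aldol iodovinyl ketone, via bis(diisopinocampheylboryl) Z-enolate 22 (not isolated)
Conditions: (−)-Ipc2BOTf (2.4 equiv), iPr2NEt (4 equiv), CH2Cl2, −78 → 0 °C; 4 (1.5 equiv), −78 → −20 °C; H2O2, MeOH, pH 7 buffer, 0 °C
Reagents that add atoms: (−)-diisopinocampheylboron triflate FC(F)(F)S(=O)(=O)OB([C@@H]1C[C@@H]2C[C@H]([C@H]1C)C2(C)C)[C@@H]1C[C@@H]2C[C@H]([C@H]1C)C2(C)C (boron and Ipc groups are in 22 only)
Why: Paterson boron aldol in which enolisation on the less hindered ethyl side gives the Z-enolate, its chair transition state gives the 14,15-syn adduct and the Ipc ligands select the Si face of the enal (C14 and C15 set), the 5-OH being masked in situ as its borinate and freed on oxidative work-up.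

Step 12
Reactants: 23 syn-aldol iodovinyl ketone
Product: 24 dioxane triol
Conditions: Me4NBH(OAc)3 (6 equiv), MeCN/AcOH (1:1), −30 °C
Reagents that add atoms: none
Why: Evans–Saksena reduction in which the 15-OH binds the triacetoxyborohydride and delivers hydride intramolecularly through a chair transition state to give the 13,15-anti diol (C13 set).

Step 13
Reactants: 24 dioxane triol
Product: 25 pentaol vinyl iodide
Conditions: 1 M aq. HCl/THF (1:3), 40 °C, N2 sweep
Reagents that add atoms: none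
Why: Acid hydrolysis of the ethylidene acetal, driven by loss of volatile acetaldehyde, frees the 9,11-diol, the iodoalkene deactivating the allylic 15-OH towards ionisation.

Step 14
Reactants: 25 pentaol vinyl iodide
Product: 26 penta-TBS ether
Conditions: TBSOTf (7 equiv), 2,6-lutidine (10 equiv), CH2Cl2, 0 → 23 °C
Reagents that add atoms: tert-butyldimethylsilyl triflate CC(C)(C)[Si](C)(C)OS(=O)(=O)C(F)(F)F
Why: Exhaustive silylation with the silyl triflate caps all five secondary hydroxyls in one operation so that only fluoride-labile groups remain for the end game.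

Step 15
Reactants: 26 penta-TBS ether
Product: 27 C3 aldehyde
Conditions: OsO4 (2 mol%), NaIO4 (4 equiv), 2,6-lutidine (2 equiv), 1,4-dioxane/H2O (3:1), 23 °C
Reagents that add atoms: sodium periodate [Na+].[O-]I(=O)(=O)=O (terminal oxidant; the aldehyde oxygen is delivered through catalytic osmium tetroxide O=[Os](=O)(=O)=O)
Why: Lemieux–Johnson cleavage in which the electron-rich monosubstituted alkene is dihydroxylated much faster than the electron-poor iodoalkene and the diol is cleaved to the aldehyde, 2,6-lutidine suppressing β-elimination.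

Step 16
Reactants: 27 C3 aldehyde; 28 propanoyl chloride
Product: 30 cis-β-lactone vinyl iodide, via methylketene 29 (not isolated)
Conditions: 28 (2.5 equiv, syringe pump), O-trimethylsilylquinidine (15 mol%), LiI (1.5 equiv), iPr2NEt (3 equiv), CH2Cl2/Et2O (9:1), −78 °C
Reagents that add atoms: none
Why: Nelson-type cinchona alkaloid/lithium-catalysed acyl halide–aldehyde cyclocondensation in which the chiral ammonium enolate of methylketene adds to the lithium-activated aldehyde and lactonises to the cis-3,4-disubstituted oxetan-2-one under catalyst control (C2 and C3 set, 3,5-anti).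

Step 17
Reactants: 30 cis-β-lactone vinyl iodide; 15 (2R,3R,4E,6E,8E,10E)-3-methyl-11-(tributylstannyl)undeca-4,6,8,10-tetraen-2-ol
Product: 31 seco β-lactone pentaene alcohol
Conditions: PdCl2(MeCN)2 (10 mol%), iPr2NEt (2 equiv), DMF/THF (1:1), 23 °C, degassed, dark
Reagents that add atoms: none
Why: Stille coupling of the vinyl iodide with the tetraenylstannane under neutral, phosphine-free conditions forms C17–C18 with retention of both alkene geometries and leaves the β-lactone, the silyl ethers and the free 27-OH untouched.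

Step 18
Reactants: 31 seco β-lactone pentaene alcohol
Product: 32 penta-TBS macrolactone
Conditions: NaHMDS (1.05 equiv), THF (0.5 mM in 31), −78 → −30 °C, 3 h, dark; AcOH (1.2 equiv), −78 °C
Reagents that add atoms: none
Why: Proposed new method: alkoxide-triggered ring-expanding translactonisation of a β-lactone (4 → 28 ring atoms), in which the sodium C27 alkoxide adds to the strained oxetan-2-one carbonyl, the bridged tetrahedral intermediate collapses by cleaving the endocyclic C1–O3 bond (release of roughly 95 kJ/mol of ring strain makes the acyl transfer irreversible without any coupling reagent), C2 and C3 are not touched and keep their configuration, and high dilution favours the intramolecular path; the closest known reactions are the acyl–oxygen opening of β-lactones by alkoxides, the alkoxide opening of N-acyl β-lactams (Holton–Ojima coupling) and the translactonisation ring expansions of hydroxylated macrolides.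

Step 19
Reactants: 32 penta-TBS macrolactone
Product: 33 CNP0245606.1
Conditions: HF·pyridine, pyridine, THF, 0 → 23 °C, dark
Reagents that add atoms: none
Why: Buffered HF·pyridine removes the five silyl ethers without acid strong enough to ionise the pentaenyl carbinol at C15 or base that could open the lactone (global desilylation).

**Compound list**

1 | prop-2-yn-1-ol | C#CCO | starting material
2 | (E)-3-(tributylstannyl)prop-2-en-1-ol | CCCC[Sn](CCCC)(CCCC)/C=C/CO | intermediate (not isolated)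
3 | (E)-3-iodoprop-2-en-1-ol | OC/C=C/I | intermediate
4 | (E)-3-iodoprop-2-enal | O=C/C=C/I | intermediate
5 | cis-but-2-ene | C/C=C\C | starting material
6 | acetaldehyde | CC=O | starting material
7 | (Z)-crotyldiisopinocampheylborane (Ipc groups from (+)-α-pinene) | C/C=C\CB([C@@H]1C[C@@H]2C[C@H]([C@H]1C)C2(C)C)[C@@H]1C[C@@H]2C[C@H]([C@H]1C)C2(C)C | intermediate (not isolated)
8 | (2R,3R)-3-methylpent-4-en-2-ol | C=C[C@@H](C)[C@@H](C)O | intermediate
9 | (E)-but-2-enal | C/C=C/C=O | starting material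
10 | (2E,4R,5R)-5-hydroxy-4-methylhex-2-enal | O=C/C=C/[C@@H](C)[C@@H](C)O | intermediate
11 | (E)-pent-2-en-4-yn-1-ol | C#C/C=C/CO | starting material
12 | (E)-5-bromopent-3-en-1-yne | C#C/C=C/CBr | intermediate (not isolated)
13 | diethyl [(2E)-pent-2-en-4-yn-1-yl]phosphonate | C#C/C=C/CP(=O)(OCC)OCC | intermediate
14 | (2R,3R,4E,6E,8E)-3-methylundeca-4,6,8-trien-10-yn-2-ol (C18–C28) | C#C/C=C/C=C/C=C/[C@@H](C)[C@@H](C)O | intermediate
15 | (2R,3R,4E,6E,8E,10E)-3-methyl-11-(tributylstannyl)undeca-4,6,8,10-tetraen-2-ol (C18–C28 stannane) | CCCC[Sn](CCCC)(CCCC)/C=C/C=C/C=C/C=C/[C@@H](C)[C@@H](C)O | intermediate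
16 | pentane-1,5-diol | OCCCCCO | starting material
17 | allyl acetate | CC(=O)OCC=C | starting material
18 | (4S,8S)-undeca-1,10-diene-4,8-diol (carbinol carbons become C5 and C9) | C=CC[C@@H](O)CCC[C@H](O)CC=C | intermediate
19 | pent-1-en-3-one | C=CC(=O)CC | starting material
20 | (4E,7S,11S)-7,11-dihydroxytetradeca-4,13-dien-3-one | C=CC[C@@H](O)CCC[C@H](O)C/C=C/C(=O)CC | intermediate
21 | 1-[(4S,6S)-6-[(4S)-4-hydroxyhept-6-en-1-yl]-2-methyl-1,3-dioxan-4-yl]butan-2-one, 2-methyl cis to both ring substituents (O9/O11 ethylidene acetal, C13 ethyl ketone, free 5-OH) | C=CC[C@@H](O)CCC[C@@H]1O[C@H](C)O[C@@H](C1)CC(=O)CC | intermediate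
22 | Z-enol borinate of 21: O13–B(Ipc)2 on the C13=C14 enolate and O5–B(Ipc)2 | C=CC[C@@H](OB([C@@H]2C[C@@H]3C[C@H]([C@H]2C)C3(C)C)[C@@H]2C[C@@H]3C[C@H]([C@H]2C)C3(C)C)CCC[C@@H]1O[C@H](C)O[C@@H](C1)C/C(OB([C@@H]2C[C@@H]3C[C@H]([C@H]2C)C3(C)C)[C@@H]2C[C@@H]3C[C@H]([C@H]2C)C3(C)C)=C/C | intermediate (not isolated)
23 | aldol adduct: 21 extended at C14 by CH(CH3)–CH(OH)–CH=CH–I (E), C13 ketone, 14-Me/15-OH syn, C14 and C15 as in the target | C=CC[C@@H](O)CCC[C@@H]1O[C@H](C)O[C@@H](C1)CC(=O)[C@@H](C)[C@H](O)/C=C/I | intermediate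
24 | 23 with the C13 ketone reduced to the alcohol, 13-OH anti to 15-OH (C13 as in the target) | C=CC[C@@H](O)CCC[C@@H]1O[C@H](C)O[C@@H](C1)C[C@@H](O)[C@@H](C)[C@H](O)/C=C/I | intermediate
25 | (1E)-1-iodo-4-methylhexadeca-1,15-diene-3,5,7,9,13-pentol, stereocentres as at C15, C14, C13, C11, C9, C5 of the target | C=CC[C@@H](O)CCC[C@H](O)C[C@H](O)C[C@@H](O)[C@@H](C)[C@H](O)/C=C/I | intermediate
26 | penta(tert-butyldimethylsilyl) ether of 25 | C=CC[C@@H](O[Si](C)(C)C(C)(C)C)CCC[C@H](O[Si](C)(C)C(C)(C)C)C[C@H](O[Si](C)(C)C(C)(C)C)C[C@@H](O[Si](C)(C)C(C)(C)C)[C@@H](C)[C@H](O[Si](C)(C)C(C)(C)C)/C=C/I | intermediate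
27 | C3 aldehyde: 26 with the terminal alkene cleaved to CHO (C3–C17, five OTBS, (E)-vinyl iodide) | O=CC[C@@H](O[Si](C)(C)C(C)(C)C)CCC[C@H](O[Si](C)(C)C(C)(C)C)C[C@H](O[Si](C)(C)C(C)(C)C)C[C@@H](O[Si](C)(C)C(C)(C)C)[C@@H](C)[C@H](O[Si](C)(C)C(C)(C)C)/C=C/I | intermediate
28 | propanoyl chloride | CCC(=O)Cl | starting material
29 | methylketene | CC=C=O | intermediate (not isolated)
30 | (3S,4R)-3-methyl-4-substituted oxetan-2-one (cis), the 4-substituent being the C4–C17 chain of 27 | O=C1[C@@H](C)[C@H](O1)C[C@@H](O[Si](C)(C)C(C)(C)C)CCC[C@H](O[Si](C)(C)C(C)(C)C)C[C@H](O[Si](C)(C)C(C)(C)C)C[C@@H](O[Si](C)(C)C(C)(C)C)[C@@H](C)[C@H](O[Si](C)(C)C(C)(C)C)/C=C/I | intermediate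
31 | 30 with iodine replaced by the all-E tetraenyl chain of 15: C1–C28 seco compound, β-lactone, all-E C16–C25 pentaene, free 27-OH | O=C1[C@@H](C)[C@H](O1)C[C@@H](O[Si](C)(C)C(C)(C)C)CCC[C@H](O[Si](C)(C)C(C)(C)C)C[C@H](O[Si](C)(C)C(C)(C)C)C[C@@H](O[Si](C)(C)C(C)(C)C)[C@@H](C)[C@H](O[Si](C)(C)C(C)(C)C)/C=C/C=C/C=C/C=C/C=C/[C@@H](C)[C@@H](C)O | intermediate
32 | 5,9,11,13,15-penta-O-TBS ether of the target (28-membered lactone, free 3-OH) | O=C1[C@@H](C)[C@H](O)C[C@@H](O[Si](C)(C)C(C)(C)C)CCC[C@H](O[Si](C)(C)C(C)(C)C)C[C@H](O[Si](C)(C)C(C)(C)C)C[C@@H](O[Si](C)(C)C(C)(C)C)[C@@H](C)[C@H](O[Si](C)(C)C(C)(C)C)/C=C/C=C/C=C/C=C/C=C/[C@@H](C)[C@@H](C)O1 | intermediate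
33 | CNP0245606.1 | C[C@H]1[C@H](O)/C=C/C=C/C=C/C=C/C=C/[C@@H](C)[C@@H](C)OC(=O)[C@@H](C)[C@H](O)C[C@@H](O)CCC[C@H](O)C[C@H](O)C[C@H]1O | target

**Totals and risks**

Total step count: 19 (one-pot sequences counted once). Longest linear sequence: 12 steps (16 → 33, steps 8–19).

Three steps most likely to fail:

Step 18 (the new ring expansion). Likely failure modes are oligomerisation, or silyl migration from O5 to the newly freed 3-alkoxide followed by δ-lactone formation. The fallback uses known chemistry, sets out from 30 (with 15) and returns at 33. LiOH in THF/H2O opens 30 to the β-hydroxy acid F1. TBSOTf/2,6-lutidine gives the 3-O-TBS silyl ester F2, and K2CO3 in MeOH/H2O cleaves the silyl ester to the 3-O-TBS acid F3. Yamaguchi esterification (2,4,6-trichlorobenzoyl chloride, Et3N, DMAP, toluene) with 15 gives the iodide–stannane ester F4. Intramolecular Stille coupling (Pd2(dba)3, AsPh3, iPr2NEt, DMF/THF, 1 mM) closes the 28-membered ring at C17–C18 to the hexa-TBS macrolactone F5, and HF·pyridine then gives 33.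

Step 9 (statistical mono-metathesis, at best about half of the material per pass). The fallback sets out from 16 and returns at 21. Monosilylation (NaH, TBSCl, THF) gives 5-[(tert-butyldimethylsilyl)oxy]pentan-1-ol F6. The iridium allylation of step 8 gives (4S)-8-[(tert-butyldimethylsilyl)oxy]oct-1-en-4-ol F7. Cross-metathesis with 19, now on a single alkene, gives the hydroxy enone F8, and the conditions of step 10 give the dioxane silyl ether F9. HF·pyridine frees the primary alcohol F10, and Dess–Martin periodinane gives the aldehyde F11. Brown allylation with (+)-Ipc2B(allyl) at −78 °C, which leaves the ketone alone, sets C5 and gives 21.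

Step 11 (aldol). Enolisation could occur at C12 instead of C14, facial control rests on the reagent alone, and the 5-OH is free. The fallback sets out from 19 and 4 and returns at 23; it moves the aldol to 19, which can enolise only at its ethyl group. (−)-Ipc2BOTf/iPr2NEt and then 4 give the syn-aldol vinyl ketone F12. TESOTf/2,6-lutidine gives the triethylsilyl ether F13. Cross-metathesis with excess 18 gives the enone F14, and the conditions of step 10 give the dioxane F15. HF·pyridine removes the triethylsilyl group to give 23.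

**Further compounds**

F1 | step 18 | β-hydroxy acid from 30 (C1 acid, free 3-OH, five OTBS, vinyl iodide) | OC(=O)[C@@H](C)[C@H](O)C[C@@H](O[Si](C)(C)C(C)(C)C)CCC[C@H](O[Si](C)(C)C(C)(C)C)C[C@H](O[Si](C)(C)C(C)(C)C)C[C@@H](O[Si](C)(C)C(C)(C)C)[C@@H](C)[C@H](O[Si](C)(C)C(C)(C)C)/C=C/I
F2 | step 18 | 3-O-TBS ether TBS ester of F1 | CC(C)(C)[Si](C)(C)OC(=O)[C@@H](C)[C@H](O[Si](C)(C)C(C)(C)C)C[C@@H](O[Si](C)(C)C(C)(C)C)CCC[C@H](O[Si](C)(C)C(C)(C)C)C[C@H](O[Si](C)(C)C(C)(C)C)C[C@@H](O[Si](C)(C)C(C)(C)C)[C@@H](C)[C@H](O[Si](C)(C)C(C)(C)C)/C=C/I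
F3 | step 18 | 3-O-TBS acid (C1–C17, six OTBS, vinyl iodide) | OC(=O)[C@@H](C)[C@H](O[Si](C)(C)C(C)(C)C)C[C@@H](O[Si](C)(C)C(C)(C)C)CCC[C@H](O[Si](C)(C)C(C)(C)C)C[C@H](O[Si](C)(C)C(C)(C)C)C[C@@H](O[Si](C)(C)C(C)(C)C)[C@@H](C)[C@H](O[Si](C)(C)C(C)(C)C)/C=C/I
F4 | step 18 | ester of F3 with the 27-OH of 15 (vinyl iodide and tetraenylstannane termini) | CCCC[Sn](CCCC)(CCCC)/C=C/C=C/C=C/C=C/[C@@H](C)[C@@H](C)OC(=O)[C@@H](C)[C@H](O[Si](C)(C)C(C)(C)C)C[C@@H](O[Si](C)(C)C(C)(C)C)CCC[C@H](O[Si](C)(C)C(C)(C)C)C[C@H](O[Si](C)(C)C(C)(C)C)C[C@@H](O[Si](C)(C)C(C)(C)C)[C@@H](C)[C@H](O[Si](C)(C)C(C)(C)C)/C=C/I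
F5 | step 18 | 3,5,9,11,13,15-hexa-O-TBS ether of the target | O=C1[C@@H](C)[C@H](O[Si](C)(C)C(C)(C)C)C[C@@H](O[Si](C)(C)C(C)(C)C)CCC[C@H](O[Si](C)(C)C(C)(C)C)C[C@H](O[Si](C)(C)C(C)(C)C)C[C@@H](O[Si](C)(C)C(C)(C)C)[C@@H](C)[C@H](O[Si](C)(C)C(C)(C)C)/C=C/C=C/C=C/C=C/C=C/[C@@H](C)[C@@H](C)O1
F6 | step 9 | 5-[(tert-butyldimethylsilyl)oxy]pentan-1-ol | CC(C)(C)[Si](C)(C)OCCCCCO
F7 | step 9 | (4S)-8-[(tert-butyldimethylsilyl)oxy]oct-1-en-4-ol | CC(C)(C)[Si](C)(C)OCCCC[C@H](O)CC=C
F8 | step 9 | (4E,7S)-11-[(tert-butyldimethylsilyl)oxy]-7-hydroxyundec-4-en-3-one | CC(C)(C)[Si](C)(C)OCCCC[C@H](O)C/C=C/C(=O)CC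
F9 | step 9 | cis-2-methyl-1,3-dioxane ethyl ketone with a 4-(TBS-oxy)butyl chain (as 21 but C5 = CH2OTBS) | CC(C)(C)[Si](C)(C)OCCCC[C@@H]1O[C@H](C)O[C@@H](C1)CC(=O)CC
F10 | step 9 | primary alcohol from F9 | OCCCC[C@@H]1O[C@H](C)O[C@@H](C1)CC(=O)CC
F11 | step 9 | C5 aldehyde from F10 | O=CCCC[C@@H]1O[C@H](C)O[C@@H](C1)CC(=O)CC
F12 | step 11 | (6E)-5-hydroxy-7-iodo-4-methylhepta-1,6-dien-3-one, 4,5-syn, configured as C14/C15 of the target | C=CC(=O)[C@@H](C)[C@H](O)/C=C/I
F13 | step 11 | triethylsilyl ether of F12 | C=CC(=O)[C@@H](C)[C@H](O[Si](CC)(CC)CC)/C=C/I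
F14 | step 11 | enone from F13 and 18 (C11=C12 E, free 5-OH and 9-OH, 15-OTES) | C=CC[C@@H](O)CCC[C@H](O)C/C=C/C(=O)[C@@H](C)[C@H](O[Si](CC)(CC)CC)/C=C/I
F15 | step 11 | 15-O-triethylsilyl ether of 23 | C=CC[C@@H](O)CCC[C@@H]1O[C@H](C)O[C@@H](C1)CC(=O)[C@@H](C)[C@H](O[Si](CC)(CC)CC)/C=C/I
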